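The constants are assumed; the result is computed.

This closed, stirred vessel holds one charge of partner that two catalysed routes compete for, and each target then takes a further starting material into side product.

starting material 0.061 M; second substrate 0.500 equiv; partner 0.500 equiv; free catalyst 0.05 mol%; time 40 min

    starting material + free catalyst ⇌ catalyst intermediate A (K1 = 23 M⁻¹, k1 = 4600 M⁻¹ s⁻¹)
    partner + catalyst intermediate A → free catalyst + target (k2 = 50000 M⁻¹ s⁻¹)
    second substrate + free catalyst ⇌ catalyst intermediate B (K3 = 150 M⁻¹, k3 = 15000 M⁻¹ s⁻¹)
    partner + catalyst intermediate B → free catalyst + second product (k4 = 570 M⁻¹ s⁻¹)
    starting material + target → side product (k5 = 0.44 M⁻¹ s⁻¹)

- a species is counted by the starting material in it: one side product counts as two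
- the reaction counts as stopped when no species that holds the starting material changes by six tenths of a point or more over the second half of the time
- run time (flask): 40 min

- which holds at 40 min: what has brought the reaction to rest, or that it has not come to rest (no working catalyst is left / the partner has run out first / all of the starting material has reacted / forward and back rates have come level / it is still moving)
- conversion of starting material at 40 min

The routes could take 0.0915 M of partner, but the vessel holds 0.0305 M, so the partner is the limiting reagent. I turn the constants into times to see how it divides.

I take the partner at half its charge, 0.01525 M. There, catalyst intermediate A lives 1.04 ms and catalyst intermediate B 9.20 ms.

The next rung is the partner itself. Step 1 alone has a half-life of 0.082 min with the whole catalyst free, but second substrate binds it 4.6 to one, so I expect the partner to pass in about 0.331 min. That is far longer than either lifetime, so both intermediates stay steady while it falls.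

With the other charges held, this gives 6.08 for the split σ, the target made per second product made. It is the ratio of the two capture rates, 0.61, times the chance that intermediate A meets partner before falling back, 0.792, over the same chance for intermediate B, 0.0800.

The slowest rung is step 5, where target has a half-life of 0.43 min at the charged starting material. If each target ends up costing two starting materials, the conversion is two times the partner equivalents times σ/(1+σ), 85.9%. Even at the 14.1% of starting material that leaves, I reckon the target's half-life at 3.05 min, shorter than 40 min, so I keep that count.

The forecast gives the partner has run out first and 83%, holding that “the uncatalysed side reaction consumes essentially all the target”.

The flask gives the partner has run out first and 84.5%, with 0% of the partner left. Its second product reads 0.00472 M, so partner charge less that, over that, reads a split of 5.46 against my σ of 6.08.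

In the neighbouring flask with 0.24 M of starting material, same equivalents and time, σ falls to 2.26, which gives 69.3%. That neighbouring flask reaches 71.3%, with 0% of its partner left.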